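Two questions stood on flask epsilon, which was still being followed: its apparent orders at fixed conversion.

in all of them: substrate 5.0 × 10⁻⁴ M; second catalyst 0.70 µM

|  | coupling partner | free catalyst | remark |
|---|---|---|---|
| epsilon | 0.50 mM | 1 µM | the very flask that is asked about, followed so far |
| beta | 1 mM | 1 µM | run made earlier |
| flask | 0.500 mM | 1.0 µM |  |

| run | time / min | target / % |
|---|---|---|
| epsilon | 0.500 | 23.1 |
| epsilon | 1.00 | 51.4 |
| epsilon | 1.33 | 65.3 |
| epsilon | 2.00 | 81.7 |
| epsilon | 2.50 | 87.8 |
| beta | 0.417 | 19.3 |
| beta | 0.667 | 36.7 |
| beta | 1.33 | 71.4 |
| beta | 2.50 | 94.6 |
| beta | 5.00 | 99.8 |

(standard deviation of a reading: 0.3 percentage points)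

- apparent order in free catalyst when 5.0% of the substrate are converted (percent change of the rate of making target for one percent more free catalyst charged)
- apparent order in coupling partner when 5.0% of the substrate are converted (percent change of the rate of making target for one percent more coupling partner charged)

- "the catalyst" is free catalyst with its forms; second catalyst is a second catalyst
- no earlier run changes the charge of free catalyst; that part of a forecast is a guess
- what has left substrate counts as converted, also if it is not yet product

I bracketed the order in free catalyst and estimated the one in coupling partner. Target cannot exceed what has left substrate. So if substrate falls as exp(−kt), with k its first-order constant of loss, each target reading sets a floor on k. Epsilon's last reading gave 0.841 min⁻¹, the conversion floor. The time τ to 5.0% conversion is the logarithm of the inverse fraction of substrate left, divided by k, so on that first-order picture τ was at most 0.0610 min.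

At 5.0% conversion the converted share of substrate is the same whatever the charge. If free catalyst ran the substrate step, more of it would shorten τ and the order would lie near 0. If it ran the coupling, the order would lie near 1. I leaned to the lower end, as a guess.

For coupling partner, both runs were read at 1.33 min. Beta, with twice epsilon's charge, read 71.4% target against epsilon's 65.3%, a mean order over that time of 0.129. I took that as my estimate, though it was read later than τ.

The forecast gave 0.9 for free catalyst, inside my bracket, saying “The catalyst order is a guess.” Its 0.4 for coupling partner was higher than my reading.

The flask gave 0.014 in free catalyst and 0.14 in coupling partner.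

    second catalyst + open intermediate ⇌ catalyst intermediate (K = 2530 M⁻¹, k = 44700 M⁻¹ s⁻¹)
    free catalyst → spent catalyst (k = 8.29 × 10⁻⁶ s⁻¹)
    substrate + free catalyst → free catalyst + open intermediate (k = 36800 M⁻¹ s⁻¹)
    coupling partner + catalyst intermediate → second catalyst + target (k = 2.36 × 10⁵ M⁻¹ s⁻¹)

In flask epsilon the substrate constant 2.21 min⁻¹ stood above the floor, and 5.0% conversion came at 0.0232 min, earlier than the ceiling 0.0610 min. In beta, the same floor from its reading at 2.50 min gave 1.17 min⁻¹, lower than that run's 2.21 min⁻¹. At 0.315 min in flask epsilon, open intermediate was made 1.91 times faster than it was used up, each step taken net. At 1.20 min that flask held 32.5% open intermediate beside 60.4% target.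

The readings were computed with made-up constants, and the scatter is random.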